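**Strategy.** In germacranolide numbering, the α-methylene-γ-butyrolactone ring (C6, C7, C11, C12, O6) is treated as a 2-alkenylcyclobutanone plus one oxygen, and the C9 hydroxyl with the exocyclic C13 as a ring-opened tetrahydropyran. The key step is a keteniminium–alkene [2+2] between an iodoalkenyl keteniminium (C6=C12) and the C7=C11 alkene of an enantiopure cis-2,3-disubstituted 3,6-dihydro-2H-pyran (ring oxygen O9, ring CH2 C13); it forms C6–C7 and C11–C12 together and relays C8/C9 to C7 and C6. Baeyer–Villiger oxygen insertion then gives the lactone, Negishi coupling and ring-closing metathesis at C1=C10 close the ten-membered ring, and ether cleavage–elimination finally releases O9–H and C11=C13.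

Key step: step 9

Remark: atom labels follow germacranolide numbering: C1–C10 ring, C11 (lactone α-carbon), C12 (lactone C=O), C13 (exocyclic CH2), C14 (ester carbon), C15 (methyl); O6, O8 and O9 sit on C6, C8 and C9.
Assumption: allyl methoxymethyl ether (4), (+)-B-methoxydiisopinocampheylborane and but-3-enylzinc bromide solution (22) are bought as such.

Step 1
Reactants: 1 acrolein
Product: 3 2-bromoacrolein (2-bromoprop-2-enal), via 2,3-dibromopropanal 2 (not isolated)
Conditions: Br2, CH2Cl2, −78 °C; then Et3N, −78 → 0 °C; used at once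
Reagents that add atoms: bromine, BrBr
Why: Bromine addition to the enal followed by E1cB loss of HBr (bromination–dehydrobromination) should give the α-bromo enal.

Step 2
Reactants: 3 2-bromoacrolein; 4 allyl methoxymethyl ether
Product: 7 (3R,4S)-2-bromo-4-(methoxymethoxy)hexa-1,5-dien-3-ol, via allylborane 5 (not isolated), via borinate 6 (not isolated)
Conditions: 4, s-BuLi, THF, −78 °C; (+)-Ipc2BOMe; BF3·OEt2; then 3, −78 °C; NaOH, H2O2, 0 °C → rt
Reagents that add atoms: none
Why: γ-Alkoxyallylboration through a closed chair transition state: the (Z)-alkoxyallyl geometry should give the syn C8–O/C9–O relation and the isopinocampheyl groups from (−)-α-pinene the absolute configuration, so C8 and C9 are set here.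

Step 3
Reactants: 7 the bromo dienol; 8 allyl bromide
Product: 9 (3R,4S)-3-(allyloxy)-2-bromo-4-(methoxymethoxy)hexa-1,5-diene
Conditions: NaH, allyl bromide, Bu4NI (cat.), THF, 0 °C → rt
Reagents that add atoms: allyl bromide (8), C=CCBr
Why: Williamson etherification of the secondary alkoxide puts the future C13 on O9; vinyl bromide and MOM ether are inert.

Step 4
Reactants: 9 the triene
Product: 10 (2R,3S)-2-(1-bromovinyl)-3-(methoxymethoxy)-3,6-dihydro-2H-pyran
Conditions: Grubbs II catalyst (2 mol%), CH2Cl2, 40 °C
Reagents that add atoms: none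
Why: Ring-closing metathesis of the two monosubstituted alkenes should close the six-membered ring (C7=C11), while the 1-bromovinyl group does not engage the ruthenium carbene.

Step 5
Reactants: 10 the bromovinyl dihydropyran
Product: 11 methyl 2-[(2S,3S)-3-(methoxymethoxy)-3,6-dihydro-2H-pyran-2-yl]acrylate
Conditions: Pd(OAc)2 (5 mol%), PPh3, CO (1 atm), MeOH, Et3N, DMF, 60 °C
Reagents that add atoms: carbon monoxide, [C-]#[O+]; methanol, CO
Why: Palladium-catalysed alkoxycarbonylation of the vinyl bromide (oxidative addition, CO insertion, methanolysis) installs C14 as the α-substituted acrylate without touching the allylic ethers.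

Step 6
Reactants: 12 pent-3-yn-1-ol
Product: 14 (E)-4-iodopent-3-en-1-ol, via alkenylzirconocene 13 (not isolated)
Conditions: Cp2Zr(H)Cl (2.5 equiv), THF, rt → 50 °C; then I2, 0 °C
Reagents that add atoms: iodine, II
Why: syn-Hydrozirconation with equilibration of zirconium to the methyl-bearing carbon, then iodinolysis with retention, should give the (E)-2-iodoalkene (future C4=C5 geometry).

Step 7
Reactants: 14 the iodo alcohol
Product: 15 (E)-4-iodopent-3-enoic acid
Conditions: CrO3, H2SO4, acetone, 0 °C
Reagents that add atoms: water, O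
Why: Jones oxidation of the primary homoallylic alcohol gives the β,γ-unsaturated acid, and the acidic medium avoids conjugation of the double bond.

Step 8
Reactants: 15 the iodo acid
Product: 17 (E)-4-iodo-N,N-dimethylpent-3-enamide, via acid chloride 16 (not isolated)
Conditions: (COCl)2, DMF (cat.), CH2Cl2, 0 °C; then Me2NH (2 M in THF), 0 °C
Reagents that add atoms: dimethylamine, CNC
Why: Acid chloride formation and aminolysis give the tertiary amide needed for keteniminium formation.

Step 9
Reactants: 11 the acrylate dihydropyran; 17 the iodo amide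
Product: 20 cis-fused pyrano-cyclobutanone (C12 ketone; C6 bearing the (E)-2-iodoprop-1-enyl group exo, trans to C8; H7/H11 cis; 8-OMOM and the C9 acrylate unit cis to each other and trans to C6), via keteniminium triflate 18 (not isolated), via cyclobutaniminium triflate 19 (not isolated)
Conditions: 17 (1.5 equiv), Tf2O, 2,6-di-tert-butyl-4-methylpyridine, ClCH2CH2Cl, −20 °C → rt; then 11, 70 °C; NaHCO3 aq., rt; DBU (cat.), CH2Cl2, rt
Reagents that add atoms: water, O
Why: The amide is turned into the electrophilic keteniminium 18, whose central carbon C12 is attacked by C11 of the ring alkene of 11; the cation developing at C7 is then closed by C6, so that C11–C12 and C6–C7 form in one stepwise [2+2] event (19), and hydrolysis gives the ketone. The closest known reaction type is the intermolecular keteniminium–olefin (ketene–alkene) [2+2] cycloaddition to unactivated cis-cycloalkenes. The four-membered ring is closed as an intermolecular cycloaddition, suprafacial on the alkene, which makes the pyran/cyclobutanone fusion cis. C7 and C11 are set by attack on the half-chair face opposite to the pseudo-axial C8–OMOM and the C9 substituent (both fixed in step 2), and C6 is set thermodynamically (side chain exo) by enolisation with DBU. The step needs regioselectivity (C12 to C11, not C7) and chemoselectivity: the first bond should form at the less hindered alkene carbon next to the C13 methylene, leaving the cation at C7 beside the more substituted C8, and the acrylate and the iodoalkene are too electron-poor to compete.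

Step 10
Reactants: 20 the cyclobutanone
Product: 21 iodoalkenyl γ-lactone fused to the tetrahydropyran (O6 inserted between C12 and C6; trans H6/H7)
Conditions: 30% H2O2, AcOH, 0 °C → rt
Reagents that add atoms: hydrogen peroxide, OO
Why: Baeyer–Villiger oxidation of the strained cyclobutanone: the secondary allylic C6 should migrate with retention in preference to C11 (deactivated by the β-oxygen), and hydrogen peroxide in acetic acid leaves acrylate and iodoalkene untouched.

Step 11
Reactants: 21 the iodoalkenyl lactone; 22 but-3-enylzinc bromide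
Product: 23 diene lactone (C4 now carries the C3–C2–C1=CH2 chain; 4E)
Conditions: 22 (0.5 M in THF), Pd(PPh3)4 (5 mol%), THF, rt
Reagents that add atoms: but-3-enylzinc bromide (22), C=CCC[Zn]Br
Why: Negishi sp2–sp3 coupling with retention of the alkene geometry; oxidative addition into C–I should be much faster than ionisation of the allylic lactone.

Step 12
Reactants: 23 the diene lactone
Product: 24 bridged macrocycle (ten-membered ring closed at C1=C10, ring-cis; pyran and lactone intact; O8-MOM)
Conditions: Grubbs II catalyst (10 mol%), toluene (1 mM), 80 °C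
Reagents that add atoms: none
Why: Ring-closing metathesis between the terminal alkene and the acrylate at high dilution; the ring-cis (CIP E) C1=C10 geometry is the one a ten-membered ring should adopt, and the fused pyran and lactone hold C5 and C10 on the same face.

Step 13
Reactants: 24 the MOM ether
Product: 25 the C8 alcohol (O9 still in the pyran)
Conditions: Me2BBr (2 equiv), CH2Cl2, −78 °C; then NaHCO3 aq.
Reagents that add atoms: none
Why: Lewis acid-assisted acetal cleavage: bromodimethylborane cleaves MOM ethers at −78 °C, where the cyclic ether should not yet open.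

Step 14
Reactants: 25 the alcohol; 26 methacrylic anhydride
Product: 27 the 8-O-methacrylate
Conditions: methacrylic anhydride, DMAP, Et3N, CH2Cl2, 0 °C → rt
Reagents that add atoms: methacrylic anhydride (26), C=C(C)C(=O)OC(=O)C(C)=C
Why: DMAP-catalysed acylation; O9 is still locked in the tetrahydropyran, so only O8 can react.

Step 15
Reactants: 27 the methacrylate
Product: 29 the target CNP0282644.1, via bromo borinate 28 (not isolated)
Conditions: Me2BBr (3 equiv), CH2Cl2, −78 → 0 °C; then DBU, 0 °C; NH4Cl aq.
Reagents that add atoms: none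
Why: Lewis acid-assisted SN2 opening of the cyclic ether by bromide at the primary C13, then E2/E1cB loss of HBr from the α-bromomethyl lactone, should unveil C11=C13 and, on work-up of the O9 borinate, the C9 hydroxyl; O9 stays borylated during base treatment and cannot re-add.

**Compound list**

1 | acrolein | C=CC=O | starting material
2 | 2,3-dibromopropanal | O=CC(Br)CBr | intermediate
3 | 2-bromoacrolein | C=C(Br)C=O | intermediate
4 | allyl methoxymethyl ether | C=CCOCOC | starting material
5 | [(Z)-3-(methoxymethoxy)allyl]bis(isopinocampheyl)borane, Ipc from (−)-α-pinene | COCO/C=C\CB([C@H]1C[C@H]2C[C@@H]([C@@H]1C)C2(C)C)[C@H]1C[C@H]2C[C@@H]([C@@H]1C)C2(C)C | intermediate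
6 | bis(isopinocampheyl)borinate of 7 | COCO[C@H]([C@@H](OB([C@H]1C[C@H]2C[C@@H]([C@@H]1C)C2(C)C)[C@H]1C[C@H]2C[C@@H]([C@@H]1C)C2(C)C)C(Br)=C)C=C | intermediate
7 | (3R,4S)-2-bromo-4-(methoxymethoxy)hexa-1,5-dien-3-ol | COCO[C@H]([C@@H](O)C(Br)=C)C=C | intermediate
8 | allyl bromide | C=CCBr | starting material
9 | (3R,4S)-3-(allyloxy)-2-bromo-4-(methoxymethoxy)hexa-1,5-diene | COCO[C@H]([C@@H](OCC=C)C(Br)=C)C=C | intermediate
10 | (2R,3S)-2-(1-bromovinyl)-3-(methoxymethoxy)-3,6-dihydro-2H-pyran | COCO[C@H]1C=CCO[C@H]1C(Br)=C | intermediate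
11 | methyl 2-[(2S,3S)-3-(methoxymethoxy)-3,6-dihydro-2H-pyran-2-yl]acrylate | COCO[C@H]1C=CCO[C@H]1C(=C)C(=O)OC | intermediate
12 | pent-3-yn-1-ol | CC#CCCO | starting material
13 | (E)-alkenylzirconocene chloride of the zirconium alkoxide of 12 | C/C(=C\CCO[Zr](Cl)(C1C=CC=C1)C1C=CC=C1)[Zr](Cl)(C1C=CC=C1)C1C=CC=C1 | intermediate
14 | (E)-4-iodopent-3-en-1-ol | C/C(I)=C\CCO | intermediate
15 | (E)-4-iodopent-3-enoic acid | C/C(I)=C\CC(=O)O | intermediate
16 | (E)-4-iodopent-3-enoyl chloride | C/C(I)=C\CC(=O)Cl | intermediate
17 | (E)-4-iodo-N,N-dimethylpent-3-enamide | C/C(I)=C\CC(=O)N(C)C | intermediate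
18 | N,N-dimethyl keteniminium triflate (C6=C12=N+) | C/C(I)=C\C=C=[N+](C)C.[O-]S(=O)(=O)C(F)(F)F | intermediate
19 | cyclobutaniminium triflate ([2+2] adduct) | COCO[C@H]1[C@H]2[C@@H](CO[C@H]1C(=C)C(=O)OC)C(=[N+](C)C)[C@@H]2/C=C(\C)I.[O-]S(=O)(=O)C(F)(F)F | intermediate
20 | cis-fused pyrano-cyclobutanone, C6 side chain exo | COCO[C@H]1[C@H]2[C@@H](CO[C@H]1C(=C)C(=O)OC)C(=O)[C@@H]2/C=C(\C)I | intermediate
21 | iodoalkenyl γ-lactone fused to the tetrahydropyran | COCO[C@H]1[C@H]2[C@@H](CO[C@H]1C(=C)C(=O)OC)C(=O)O[C@@H]2/C=C(\C)I | intermediate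
22 | but-3-enylzinc bromide | C=CCC[Zn]Br | starting material
23 | diene lactone (RCM precursor) | COCO[C@H]1[C@H]2[C@@H](CO[C@H]1C(=C)C(=O)OC)C(=O)O[C@@H]2/C=C(\C)CCC=C | intermediate
24 | bridged macrocycle, O8-MOM, O9–C13 ether intact | COCO[C@H]1[C@H]2[C@@H]3C(=O)O[C@@H]2/C=C(\C)CC/C=C(/C(=O)OC)[C@@H]1OC3 | intermediate
25 | bridged macrocycle, free C8–OH | O[C@H]1[C@H]2[C@@H]3C(=O)O[C@@H]2/C=C(\C)CC/C=C(/C(=O)OC)[C@@H]1OC3 | intermediate
26 | methacrylic anhydride | C=C(C)C(=O)OC(=O)C(C)=C | starting material
27 | bridged macrocycle, 8-O-methacrylate | C=C(C)C(=O)O[C@H]1[C@H]2[C@@H]3C(=O)O[C@@H]2/C=C(\C)CC/C=C(/C(=O)OC)[C@@H]1OC3 | intermediate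
28 | α-bromomethyl lactone, O9 dimethylborinate | C=C(C)C(=O)O[C@H]1[C@H]2[C@@H](CBr)C(=O)O[C@@H]2/C=C(\C)CC/C=C(/C(=O)OC)[C@@H]1OB(C)C | intermediate
29 | CNP0282644.1 (6R,7S,8S,9S) | C=C(C)C(=O)O[C@H]1[C@H]2C(=C)C(=O)O[C@@H]2/C=C(\C)CC/C=C(/C(=O)OC)[C@@H]1O | target

**Totals.** 15 steps in all; the longest linear sequence is 12 steps (steps 1–5 and 9–15).

**Steps most likely to fail**

Step 9 (key cycloaddition). The alkene of 11 carries two allylic oxygens and may react sluggishly, the ether oxygens may attack the keteniminium, and the first C–C bond may form with incomplete regiocontrol. The fallback changes the two-carbon partner to a halogen-activated ketene under neutral thermal conditions. It sets out from acid 15 and pyran 11. The dianion of 15 (LDA, THF, −78 °C) should be chlorinated with CCl4 to racemic 2-chloro-(E)-4-iodopent-3-enoic acid F1, and oxalyl chloride should give 2-chloro-(E)-4-iodopent-3-enoyl chloride F2. Slow addition of F2 to 11 and Et3N in refluxing CH2Cl2 should generate the chloro(alkenyl)ketene and give the α-chlorocyclobutanone F3 by ketene–alkene [2+2]. Zinc in acetic acid should remove the chlorine, and DBU equilibration returns the route to 20.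

Step 12 (macrocyclisation). Oligomerisation may win over closure of the ten-membered ring while the pyran keeps the system bridged and strained. The fallback opens the pyran first and sets out from 23. KHMDS (THF, −78 °C) followed by TBSOTf should open the pyran by E1cB and trap O9, giving the seco α-methylene lactone O9-TBS ether F4. Ring-closing metathesis on this flexible system should give the macrocycle F5 (O8-MOM, O9-TBS). Me2BBr at −78 °C should free O8 to give the alcohol F6, methacrylic anhydride/DMAP should give the methacrylate F7, and HF·pyridine should remove the silyl group and arrive at 29.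

Step 15 (ether opening). The Lewis acid may cleave the allylic C9–O9 bond instead of C13–O9 or damage the methacrylate. The fallback is anionic and sets out from 27. LiHMDS with Me3SiCl present (THF, −78 °C) should form the C11 enolate, which opens the pyran by E1cB while the alkoxide is silylated at once, giving the O9-trimethylsilyl ether of the target F8. Citric acid in methanol should remove the silyl group and give 29.

Further compounds
F1 | step 9 | 2-chloro-(E)-4-iodopent-3-enoic acid (racemic) | C/C(I)=C\C(Cl)C(=O)O
F2 | step 9 | 2-chloro-(E)-4-iodopent-3-enoyl chloride (racemic) | C/C(I)=C\C(Cl)C(Cl)=O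
F3 | step 9 | α-chlorocyclobutanone (chlorine exo at C6, otherwise as 20) | COCO[C@H]1[C@H]2[C@@H](CO[C@H]1C(=C)C(=O)OC)C(=O)[C@@]2(Cl)/C=C(\C)I
F4 | step 12 | seco α-methylene lactone, O8-MOM, O9-TBS | COCO[C@H]([C@@H](O[Si](C)(C)C(C)(C)C)C(=C)C(=O)OC)[C@H]1C(=C)C(=O)O[C@@H]1/C=C(\C)CCC=C
F5 | step 12 | macrocycle, O8-MOM, O9-TBS | COCO[C@H]1[C@H]2C(=C)C(=O)O[C@@H]2/C=C(\C)CC/C=C(/C(=O)OC)[C@@H]1O[Si](C)(C)C(C)(C)C
F6 | step 12 | macrocycle, free C8–OH, O9-TBS | O[C@H]1[C@H]2C(=C)C(=O)O[C@@H]2/C=C(\C)CC/C=C(/C(=O)OC)[C@@H]1O[Si](C)(C)C(C)(C)C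
F7 | step 12 | macrocycle, 8-O-methacrylate, O9-TBS | C=C(C)C(=O)O[C@H]1[C@H]2C(=C)C(=O)O[C@@H]2/C=C(\C)CC/C=C(/C(=O)OC)[C@@H]1O[Si](C)(C)C(C)(C)C
F8 | step 15 | O9-trimethylsilyl ether of the target | C=C(C)C(=O)O[C@H]1[C@H]2C(=C)C(=O)O[C@@H]2/C=C(\C)CC/C=C(/C(=O)OC)[C@@H]1O[Si](C)(C)C
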